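All constants are assumed; no experiment stands behind them.

- Ja, the reagent here, is the one to follow: it is charged at less than Qi, so it is the limiting reagent if it is consumed within the run.

| flask | Qi | Ja | Wy | Rx | time |
|---|---|---|---|---|---|
| Saturday's | 0.052 M | 0.0468 M | 0.0160 M | 0.52 mM | 20 h |
| Friday's | 0.052 M | 0.0468 M | 0.0230 M | 0.52 mM | 20 h |
| Sunday's | 0.052 M | 0.0468 M | 0.0350 M | 0.52 mM | 20 h |

    2 Ym → Ez (k1 = 2.9 × 10⁶ M⁻¹ s⁻¹)
    Ja + Uv ⇌ Ja.Uv, settled at all times (K2 = 4.4 M⁻¹)
    Ja + Zo → Xo + Ym (k3 = 35000 M⁻¹ s⁻¹)
    Qi + Ym → Uv + Zo (k4 = 7900 M⁻¹ s⁻¹)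
    2 Zo → Gy (k5 = 1.4 × 10⁷ M⁻¹ s⁻¹)
    Rx → 2 Aj (k6 = 1.6 × 10⁻⁵ s⁻¹)
    Qi + Aj → Xi + Zo (k7 = 3.1 × 10⁵ M⁻¹ s⁻¹)
    Xo → Ry (k8 = 5.3 × 10⁻⁵ s⁻¹)
    Zo → Ty (k9 = 0.20 s⁻¹)
    Wy + Uv → Wy.Uv (k10 = 0.48 M⁻¹ s⁻¹)

- part of the Qi that has reacted at the end, Saturday's
- part of the Qi that has reacted at the end, Friday's
- part of the Qi that has reacted at the end, Sunday's
- what raising the concentration of Wy from its lowest to its highest value here does to the part of the Qi that has reacted (changes below 5 percentage points count as none) (it rises / it falls / no change)

- percent here means Qi units held: one Gy counts as two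
- what is said of Uv includes Ja.Uv
- two of one species on the left: rate k times its square, two consumed each time
- run time (Saturday's): 20 h

- Saturday's and Sunday's flasks look nearly the same; they differ in Wy, 0.0160 M against 0.0350 M, about twice as much on Sunday.
- In the chain, Zo takes a Ja and becomes Ym, and Ym takes a Qi and becomes Zo. Over a long chain Ym is made about as fast as it is used, so the rate of Qi loss through Ym divided by the rate of Ja loss is about one, and time and the carrier concentrations drop out of that quotient.
- Wy takes up Uv, and Uv holds Ja in a reversible pairing. Neither enters the quotient, so by my reckoning Wy may alter the pace but not where the two flasks end.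
- Beside the chain, each Rx that breaks gives two Aj, and each Aj takes one Qi without using Ja. In 20 h that costs 0.711 mM of Qi.
- The quantity to carry is the Qi spent: the Ja charged plus twice the Rx broken, here 0.04751 M.
- Divided by the Qi charged, this gives my figures: Saturday's 91.4%, Friday's 91.4%, Sunday's 91.4%, and for the trend no change.
- The forecast gives 91.3% for Saturday's, 91.3% for Friday's and 91.3% for Sunday's, each within 90.5% to 92%, with the trend no change; each figure differs from mine by 0.068 percentage points. Its ground for the trend is “Wy merely removes Uv, so it changes the speed slightly, not the endpoint”.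
- The simulation gives 91.3% for Saturday's, 91.3% for Friday's and 91.3% for Sunday's, a change of 0 points and so the trend no change, and the forecast is right. Saturday's ends with 0% of its charged Ja free and 0 M of Ja.Uv. Adding twice the Rx still unbroken at 20 h to the Qi spent gives 92.0% for Saturday's flask left until 200 h; the run gives 91.9%, with Rx at 0%.

- The neighbour like Friday's but with 0.019 M of Ja should spend 0.01971 M of Qi, which is 37.9% of its charge. The simulation gives 37.9%.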